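**Retrosynthetic overview**

1. Target 27 ⇐ hydrogenolysis of four aryl benzyl ethers ⇐ flavonol 26 ⇐ copper-catalysed hydroxylation of the C3–I bond of 3-iodoflavone 25.
2. The strategy rests on ring C (the pyran-4-one): its O1–C2 bond and the oxygen on C3 both trace back to an alkyne set between benzofuran C5 and the acyl carbon C4. Hence 25 ⇐ ICl 6-endo-dig iodocyclisation of ynone 23 (O1–C2 closes, iodine lands on C3, one ortho benzyl group leaves).
3. 23 ⇐ acyl Sonogashira coupling of terminal alkyne 18 with 2,4,6-tris(benzyloxy)benzoyl chloride 22 (ring A, from 2,4,6-trihydroxybenzoic acid).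
4. 18 ⇐ trans-dihydrobenzofuran by enantioselective rhodium-carbenoid insertion into the benzylic C–H of the vanillyl ether in diazo ester 12 (forms C2–C3, cis, then epimerised at C3) ⇐ aldehyde 7 ⇐ 2,3-dihydroxybenzaldehyde + O-benzylvanillin.
5. Ring order: dihydrofuran ring (step 10), then ring C (step 19). The guaiacyl phenol is carried as a benzyl ether, so that no phenoxide para to the benzylic C2–O1 bond can open the dihydrofuran in the hot hydroxide of step 20.

Key step: step 19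

Assumption 1: Rh2(S-PTTL)4 is taken to give the (2R,3S)-cis ester, following the sense of induction known for this class of insertion; if the opposite sense is found, Rh2(R-PTTL)4 is used with everything else unchanged.
Assumption 2: 4-(benzyloxy)-3-methoxybenzaldehyde (O-benzylvanillin) is bought; otherwise it is made from vanillin with BnBr/K2CO3.

**Route**

Step 1
Reactants: 1 2,3-dihydroxybenzaldehyde
Product: 2 3-(benzyloxy)-2-hydroxybenzaldehyde
Conditions: NaH (2.2 equiv), DMSO, rt; then BnBr (1.0 equiv); aq. HCl work-up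
Reagents that add atoms: benzyl bromide, BrCc1ccccc1
Why: Williamson etherification of the dianion, in which the 3-oxide (neither conjugated with nor chelated to the formyl group) is the more nucleophilic oxygen, so one equivalent of benzyl bromide should alkylate O3 only.

Step 2
Reactants: 2 3-(benzyloxy)-2-hydroxybenzaldehyde
Product: 3 3-(benzyloxy)-5-bromo-2-hydroxybenzaldehyde
Conditions: Br2 (1.05 equiv), NaOAc, AcOH, rt
Reagents that add atoms: bromine, BrBr
Why: Electrophilic aromatic bromination goes para to the free phenol (C5, also meta to the aldehyde), the same site as in the bromination of o-vanillin.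

Step 3
Reactants: 4 4-(benzyloxy)-3-methoxybenzaldehyde
Product: 5 [4-(benzyloxy)-3-methoxyphenyl]methanol
Conditions: NaBH4, MeOH, 0 °C
Reagents that add atoms: none
Why: Borohydride reduction of an aromatic aldehyde to the benzylic alcohol; the benzyl and methyl ethers are inert.

Step 4
Reactants: 5 [4-(benzyloxy)-3-methoxyphenyl]methanol
Product: 6 4-(benzyloxy)-3-methoxybenzyl bromide
Conditions: PBr3 (0.4 equiv), Et2O, 0 °C; used without chromatography
Reagents that add atoms: phosphorus tribromide, BrP(Br)Br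
Why: The benzylic alcohol is converted to the bromide through its phosphite ester (SN2 by bromide); the electron-rich bromide is used at once because it solvolyses easily.

Step 5
Reactants: 3 3-(benzyloxy)-5-bromo-2-hydroxybenzaldehyde; 6 4-(benzyloxy)-3-methoxybenzyl bromide
Product: 7 3-(benzyloxy)-2-{[4-(benzyloxy)-3-methoxybenzyl]oxy}-5-bromobenzaldehyde
Conditions: K2CO3, DMF, rt
Reagents that add atoms: none
Why: Williamson etherification of the hindered but acidic salicylaldehyde-type phenol with a reactive benzylic bromide under mild carbonate conditions.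

Step 6
Reactants: 7 3-(benzyloxy)-2-{[4-(benzyloxy)-3-methoxybenzyl]oxy}-5-bromobenzaldehyde
Product: 9 2-[3-(benzyloxy)-2-{[4-(benzyloxy)-3-methoxybenzyl]oxy}-5-bromophenyl]acetonitrile, via N-formyl tosylenamine 8 (not isolated)
Conditions: TosMIC (1.2 equiv), t-BuOK (2.5 equiv), DME, −40 °C; then MeOH, reflux
Reagents that add atoms: p-toluenesulfonylmethyl isocyanide (TosMIC), [C-]#[N+]CS(=O)(=O)c1ccc(C)cc1
Why: Van Leusen reductive cyanation, in which the TosMIC anion adds to the aldehyde, the oxazoline opens to the N-formyl enamine 8, and hot methanol removes the formyl group and sulfinate to give the one-carbon-homologated nitrile without any acid that could cleave the alkoxybenzyl aryl ether.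

Step 7
Reactants: 9 2-[3-(benzyloxy)-2-{[4-(benzyloxy)-3-methoxybenzyl]oxy}-5-bromophenyl]acetonitrile
Product: 10 2-[3-(benzyloxy)-2-{[4-(benzyloxy)-3-methoxybenzyl]oxy}-5-bromophenyl]acetic acid
Conditions: KOH, EtOH/H2O, reflux; then cold dilute HCl to pH 3
Reagents that add atoms: potassium hydroxide, [K+].[OH-]; water, O
Why: Base hydrolysis of the nitrile via the amide; the aryl bromide, the benzyl ethers and the alkoxybenzyl aryl ether are stable to hydroxide, and the acidification is kept cold and brief.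

Step 8
Reactants: 10 2-[3-(benzyloxy)-2-{[4-(benzyloxy)-3-methoxybenzyl]oxy}-5-bromophenyl]acetic acid
Product: 11 methyl 2-[3-(benzyloxy)-2-{[4-(benzyloxy)-3-methoxybenzyl]oxy}-5-bromophenyl]acetate
Conditions: MeI, K2CO3, DMF, rt
Reagents that add atoms: iodomethane, CI
Why: Carboxylate O-alkylation (SN2) gives the methyl ester under non-acidic conditions.

Step 9
Reactants: 11 methyl 2-[3-(benzyloxy)-2-{[4-(benzyloxy)-3-methoxybenzyl]oxy}-5-bromophenyl]acetate
Product: 12 methyl 2-[3-(benzyloxy)-2-{[4-(benzyloxy)-3-methoxybenzyl]oxy}-5-bromophenyl]-2-diazoacetate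
Conditions: p-ABSA (1.3 equiv), DBU (1.5 equiv), MeCN, 0 °C to rt
Reagents that add atoms: 4-acetamidobenzenesulfonyl azide (p-ABSA), CC(=O)Nc1ccc(cc1)S(=O)(=O)N=[N+]=[N-]
Why: Regitz diazo transfer to the DBU enolate of the arylacetate gives the donor/acceptor diazo ester.

Step 10
Reactants: 12 methyl 2-[3-(benzyloxy)-2-{[4-(benzyloxy)-3-methoxybenzyl]oxy}-5-bromophenyl]-2-diazoacetate
Product: 13 methyl (2R,3S)-7-(benzyloxy)-2-[4-(benzyloxy)-3-methoxyphenyl]-5-bromo-2,3-dihydro-1-benzofuran-3-carboxylate (cis)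
Conditions: Rh2(S-PTTL)4 (dirhodium tetrakis[N-phthaloyl-(S)-tert-leucinate], 1 mol%), toluene, −78 to −60 °C
Reagents that add atoms: none
Why: Intramolecular carbenoid C–H insertion of the donor/acceptor rhodium carbene into the ether-activated benzylic CH2 five atoms away closes the dihydrofuran ring (C2–C3 bond); the chiral carboxylate ligands choose between the two enantiotopic benzylic hydrogens and so set C2 as R, while the compact transition state places aryl and ester cis, so C3 is S here and is corrected in step 12.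

Step 11
Reactants: 13 methyl (2R,3S)-7-(benzyloxy)-2-[4-(benzyloxy)-3-methoxyphenyl]-5-bromo-2,3-dihydro-1-benzofuran-3-carboxylate; 14 ethynyl(trimethyl)silane
Product: 15 methyl (2R,3S)-7-(benzyloxy)-2-[4-(benzyloxy)-3-methoxyphenyl]-5-[(trimethylsilyl)ethynyl]-2,3-dihydro-1-benzofuran-3-carboxylate
Conditions: PdCl2(PPh3)2 (5 mol%), CuI (5 mol%), Et3N/DMF, 70 °C
Reagents that add atoms: none
Why: Sonogashira coupling at the aryl bromide (para to the ring oxygen, hence the heating); any partial epimerisation at C3 by the amine is harmless because step 12 equilibrates that centre.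

Step 12
Reactants: 15 methyl (2R,3S)-7-(benzyloxy)-2-[4-(benzyloxy)-3-methoxyphenyl]-5-[(trimethylsilyl)ethynyl]-2,3-dihydro-1-benzofuran-3-carboxylate
Product: 16 methyl (2R,3R)-7-(benzyloxy)-2-[4-(benzyloxy)-3-methoxyphenyl]-5-ethynyl-2,3-dihydro-1-benzofuran-3-carboxylate (trans)
Conditions: NaOMe (0.5 equiv), MeOH/THF, rt
Reagents that add atoms: none
Why: Methoxide removes the alkynyl silyl group and, by reversible enolisation at C3 alone, equilibrates the cis ester to the less hindered trans ester; C2 cannot enolise, so the absolute configuration from step 10 is kept and C3 reaches the target configuration under thermodynamic control.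

Step 13
Reactants: 16 methyl (2R,3R)-7-(benzyloxy)-2-[4-(benzyloxy)-3-methoxyphenyl]-5-ethynyl-2,3-dihydro-1-benzofuran-3-carboxylate
Product: 17 [(2R,3S)-7-(benzyloxy)-2-[4-(benzyloxy)-3-methoxyphenyl]-5-ethynyl-2,3-dihydro-1-benzofuran-3-yl]methanol
Conditions: LiAlH4 (1.5 equiv), THF, 0 °C; aqueous NaOH work-up
Reagents that add atoms: none
Why: Hydride reduction of the ester to the primary alcohol at low temperature leaves the unactivated terminal alkyne, the benzyl ethers and both stereocentres untouched.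

Step 14
Reactants: 17 [(2R,3S)-7-(benzyloxy)-2-[4-(benzyloxy)-3-methoxyphenyl]-5-ethynyl-2,3-dihydro-1-benzofuran-3-yl]methanol
Product: 18 [(2R,3S)-7-(benzyloxy)-2-[4-(benzyloxy)-3-methoxyphenyl]-5-ethynyl-2,3-dihydro-1-benzofuran-3-yl]methyl acetate
Conditions: Ac2O, pyridine, DMAP (cat.), CH2Cl2, rt
Reagents that add atoms: acetic anhydride, CC(=O)OC(C)=O
Why: DMAP-catalysed acetylation masks the primary alcohol against the acid chloride of step 18 and installs a group that the hydroxide of step 20 removes.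

Step 15
Reactants: 19 2,4,6-trihydroxybenzoic acid
Product: 20 benzyl 2,4,6-tris(benzyloxy)benzoate
Conditions: BnBr (4.5 equiv), K2CO3 (5 equiv), DMF, rt to 50 °C
Reagents that add atoms: benzyl bromide, BrCc1ccccc1
Why: Exhaustive Williamson benzylation of the carboxylate and the three phenols; the electron-withdrawing, hydrogen-bonded carboxyl group disfavours C-benzylation of the phloroglucinol ring.

Step 16
Reactants: 20 benzyl 2,4,6-tris(benzyloxy)benzoate
Product: 21 2,4,6-tris(benzyloxy)benzoic acid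
Conditions: KOH, dioxane/MeOH/H2O, reflux; then aq. HCl
Reagents that add atoms: potassium hydroxide, [K+].[OH-]
Why: Saponification of the hindered benzyl ester under forcing hydroxide conditions frees the acid while the aryl benzyl ethers stay.

Step 17
Reactants: 21 2,4,6-tris(benzyloxy)benzoic acid
Product: 22 2,4,6-tris(benzyloxy)benzoyl chloride
Conditions: (COCl)2 (1.5 equiv), DMF (cat.), CH2Cl2, 0 °C to rt; concentrated and used at once
Reagents that add atoms: oxalyl chloride, O=C(Cl)C(=O)Cl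
Why: Vilsmeier-type activation with oxalyl chloride/DMF converts the acid to the acid chloride, which is used crude.

Step 18
Reactants: 18 [(2R,3S)-7-(benzyloxy)-2-[4-(benzyloxy)-3-methoxyphenyl]-5-ethynyl-2,3-dihydro-1-benzofuran-3-yl]methyl acetate; 22 2,4,6-tris(benzyloxy)benzoyl chloride
Product: 23 3-[(2R,3S)-3-(acetoxymethyl)-7-(benzyloxy)-2-[4-(benzyloxy)-3-methoxyphenyl]-2,3-dihydro-1-benzofuran-5-yl]-1-[2,4,6-tris(benzyloxy)phenyl]prop-2-yn-1-one
Conditions: PdCl2(PPh3)2 (2 mol%), CuI (4 mol%), Et3N (1.5 equiv), THF, rt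
Reagents that add atoms: none
Why: Acyl Sonogashira coupling, in which oxidative addition of the aroyl chloride to zerovalent palladium and transmetalation of the copper acetylide give the ynone at room temperature, conditions that leave the acetate and the stereocentres alone.

Step 19
Reactants: 23 3-[(2R,3S)-3-(acetoxymethyl)-7-(benzyloxy)-2-[4-(benzyloxy)-3-methoxyphenyl]-2,3-dihydro-1-benzofuran-5-yl]-1-[2,4,6-tris(benzyloxy)phenyl]prop-2-yn-1-one
Product: 25 [(2R,3S)-7-(benzyloxy)-2-[4-(benzyloxy)-3-methoxyphenyl]-5-[5,7-bis(benzyloxy)-3-iodo-4-oxo-4H-chromen-2-yl]-2,3-dihydro-1-benzofuran-3-yl]methyl acetate, via O-benzyl chromenylium chloride 24 (not isolated)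
Conditions: ICl (1.1 equiv, 1 M in CH2Cl2), CH2Cl2, −78 °C, dark; aq. Na2S2O3 quench
Reagents that add atoms: iodine monochloride, ClI
Why: ICl delivers I+ to the alkyne; the alkyne carbon bonded to benzofuran C5 is para to O1 and is the β-carbon of the ynone, so positive charge builds there and one of the two equivalent ortho benzyloxy oxygens attacks it anti to iodine. The resulting O-benzyl oxonium chloride 24 is debenzylated by chloride at the benzylic carbon (SN2), releasing benzyl chloride and the neutral 3-iodochromone. The closest known reaction type is the ICl-induced cyclisation of 2-alkoxyaryl alkynyl ketones to 3-iodochromones and 3-iodoflavones. Ring C closes in the 6-endo-dig mode (O1–C2 bond); the 5-exo-dig path to an aurone would place charge on the carbon next to the carbonyl and is disfavoured. No stereocentre is formed, and C2 and C3 of the dihydrofuran are not touched by these non-acidic, low-temperature conditions. The step needs regioselectivity, secured by the para-oxygenated aryl group on the alkyne, and chemoselectivity for the alkyne over the alkoxy arenes, secured by near-stoichiometric ICl at −78 °C, fast intramolecular trapping and the acyl deactivation of ring A.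

Step 20
Reactants: 25 [(2R,3S)-7-(benzyloxy)-2-[4-(benzyloxy)-3-methoxyphenyl]-5-[5,7-bis(benzyloxy)-3-iodo-4-oxo-4H-chromen-2-yl]-2,3-dihydro-1-benzofuran-3-yl]methyl acetate
Product: 26 2-[(2R,3S)-7-(benzyloxy)-2-[4-(benzyloxy)-3-methoxyphenyl]-3-(hydroxymethyl)-2,3-dihydro-1-benzofuran-5-yl]-5,7-bis(benzyloxy)-3-hydroxy-4H-chromen-4-one
Conditions: CuI (10 mol%), 1,10-phenanthroline (20 mol%), KOH (6 equiv), DMSO/H2O (1:1), 100 °C, argon; then dilute HCl
Reagents that add atoms: potassium hydroxide, [K+].[OH-]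
Why: Ullmann-type copper-catalysed hydroxylation of the activated alkenyl C3–I bond (oxidative addition to a copper hydroxide–phenanthroline complex, then C–O reductive elimination) gives the flavonol as its enolate while the same hydroxide saponifies the acetate; with the guaiacyl oxygen benzylated, no quinone methide pathway can open the dihydrofuran.

Step 21
Reactants: 26 2-[(2R,3S)-7-(benzyloxy)-2-[4-(benzyloxy)-3-methoxyphenyl]-3-(hydroxymethyl)-2,3-dihydro-1-benzofuran-5-yl]-5,7-bis(benzyloxy)-3-hydroxy-4H-chromen-4-one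
Product: 27 2,3-dehydrosilychristin, 2-[(2R,3S)-7-hydroxy-2-(4-hydroxy-3-methoxyphenyl)-3-(hydroxymethyl)-2,3-dihydro-1-benzofuran-5-yl]-3,5,7-trihydroxy-4H-chromen-4-one
Conditions: H2 (1 atm), palladium on carbon (Pd/C, 10 wt%), THF/MeOH, rt
Reagents that add atoms: none
Why: Palladium-catalysed hydrogenolysis removes the four aryl benzyl ethers under neutral conditions that should spare the flavonol double bond and the benzylic C2–O1 bond if the reaction is stopped at full debenzylation.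

**Compound list**

1 | 2,3-dihydroxybenzaldehyde | O=Cc1cccc(O)c1O | starting material
2 | 3-(benzyloxy)-2-hydroxybenzaldehyde | O=Cc1cccc(OCc2ccccc2)c1O | intermediate
3 | 3-(benzyloxy)-5-bromo-2-hydroxybenzaldehyde | O=Cc1cc(Br)cc(OCc2ccccc2)c1O | intermediate
4 | 4-(benzyloxy)-3-methoxybenzaldehyde (O-benzylvanillin) | COc1cc(C=O)ccc1OCc1ccccc1 | starting material
5 | [4-(benzyloxy)-3-methoxyphenyl]methanol | COc1cc(CO)ccc1OCc1ccccc1 | intermediate
6 | 4-(benzyloxy)-3-methoxybenzyl bromide | COc1cc(CBr)ccc1OCc1ccccc1 | intermediate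
7 | 3-(benzyloxy)-2-{[4-(benzyloxy)-3-methoxybenzyl]oxy}-5-bromobenzaldehyde | COc1cc(COc2c(C=O)cc(Br)cc2OCc2ccccc2)ccc1OCc1ccccc1 | intermediate
8 | N-{2-[3-(benzyloxy)-2-{[4-(benzyloxy)-3-methoxybenzyl]oxy}-5-bromophenyl]-1-[(4-methylphenyl)sulfonyl]ethenyl}formamide | O=CNC(=Cc1cc(Br)cc(OCc2ccccc2)c1OCc1ccc(OCc2ccccc2)c(OC)c1)S(=O)(=O)c1ccc(C)cc1 | intermediate
9 | 2-[3-(benzyloxy)-2-{[4-(benzyloxy)-3-methoxybenzyl]oxy}-5-bromophenyl]acetonitrile | N#CCc1cc(Br)cc(OCc2ccccc2)c1OCc1ccc(OCc2ccccc2)c(OC)c1 | intermediate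
10 | 2-[3-(benzyloxy)-2-{[4-(benzyloxy)-3-methoxybenzyl]oxy}-5-bromophenyl]acetic acid | OC(=O)Cc1cc(Br)cc(OCc2ccccc2)c1OCc1ccc(OCc2ccccc2)c(OC)c1 | intermediate
11 | methyl 2-[3-(benzyloxy)-2-{[4-(benzyloxy)-3-methoxybenzyl]oxy}-5-bromophenyl]acetate | COC(=O)Cc1cc(Br)cc(OCc2ccccc2)c1OCc1ccc(OCc2ccccc2)c(OC)c1 | intermediate
12 | methyl 2-[3-(benzyloxy)-2-{[4-(benzyloxy)-3-methoxybenzyl]oxy}-5-bromophenyl]-2-diazoacetate | COC(=O)C(=[N+]=[N-])c1cc(Br)cc(OCc2ccccc2)c1OCc1ccc(OCc2ccccc2)c(OC)c1 | intermediate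
13 | methyl (2R,3S)-7-(benzyloxy)-2-[4-(benzyloxy)-3-methoxyphenyl]-5-bromo-2,3-dihydro-1-benzofuran-3-carboxylate (cis) | COc1cc([C@@H]2Oc3c(OCc4ccccc4)cc(Br)cc3[C@@H]2C(=O)OC)ccc1OCc1ccccc1 | intermediate
14 | ethynyl(trimethyl)silane | C#C[Si](C)(C)C | starting material
15 | methyl (2R,3S)-7-(benzyloxy)-2-[4-(benzyloxy)-3-methoxyphenyl]-5-[(trimethylsilyl)ethynyl]-2,3-dihydro-1-benzofuran-3-carboxylate (cis) | COc1cc([C@@H]2Oc3c(OCc4ccccc4)cc(C#C[Si](C)(C)C)cc3[C@@H]2C(=O)OC)ccc1OCc1ccccc1 | intermediate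
16 | methyl (2R,3R)-7-(benzyloxy)-2-[4-(benzyloxy)-3-methoxyphenyl]-5-ethynyl-2,3-dihydro-1-benzofuran-3-carboxylate (trans) | COc1cc([C@@H]2Oc3c(OCc4ccccc4)cc(C#C)cc3[C@H]2C(=O)OC)ccc1OCc1ccccc1 | intermediate
17 | [(2R,3S)-7-(benzyloxy)-2-[4-(benzyloxy)-3-methoxyphenyl]-5-ethynyl-2,3-dihydro-1-benzofuran-3-yl]methanol (trans) | COc1cc([C@@H]2Oc3c(OCc4ccccc4)cc(C#C)cc3[C@H]2CO)ccc1OCc1ccccc1 | intermediate
18 | [(2R,3S)-7-(benzyloxy)-2-[4-(benzyloxy)-3-methoxyphenyl]-5-ethynyl-2,3-dihydro-1-benzofuran-3-yl]methyl acetate | COc1cc([C@@H]2Oc3c(OCc4ccccc4)cc(C#C)cc3[C@H]2COC(C)=O)ccc1OCc1ccccc1 | intermediate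
19 | 2,4,6-trihydroxybenzoic acid | O=C(O)c1c(O)cc(O)cc1O | starting material
20 | benzyl 2,4,6-tris(benzyloxy)benzoate | O=C(OCc1ccccc1)c1c(OCc2ccccc2)cc(OCc2ccccc2)cc1OCc1ccccc1 | intermediate
21 | 2,4,6-tris(benzyloxy)benzoic acid | O=C(O)c1c(OCc2ccccc2)cc(OCc2ccccc2)cc1OCc1ccccc1 | intermediate
22 | 2,4,6-tris(benzyloxy)benzoyl chloride | O=C(Cl)c1c(OCc2ccccc2)cc(OCc2ccccc2)cc1OCc1ccccc1 | intermediate
23 | 3-[(2R,3S)-3-(acetoxymethyl)-7-(benzyloxy)-2-[4-(benzyloxy)-3-methoxyphenyl]-2,3-dihydro-1-benzofuran-5-yl]-1-[2,4,6-tris(benzyloxy)phenyl]prop-2-yn-1-one | COc1cc([C@@H]2Oc3c(OCc4ccccc4)cc(C#CC(=O)c4c(OCc5ccccc5)cc(OCc5ccccc5)cc4OCc4ccccc4)cc3[C@H]2COC(C)=O)ccc1OCc1ccccc1 | intermediate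
24 | 2-[(2R,3S)-3-(acetoxymethyl)-7-(benzyloxy)-2-[4-(benzyloxy)-3-methoxyphenyl]-2,3-dihydro-1-benzofuran-5-yl]-1-benzyl-5,7-bis(benzyloxy)-3-iodo-4-oxo-4H-chromen-1-ium chloride | COc1cc([C@@H]2Oc3c(OCc4ccccc4)cc(C4=C(I)C(=O)c5c(OCc6ccccc6)cc(OCc6ccccc6)cc5[O+]4Cc4ccccc4)cc3[C@H]2COC(C)=O)ccc1OCc1ccccc1.[Cl-] | intermediate
25 | [(2R,3S)-7-(benzyloxy)-2-[4-(benzyloxy)-3-methoxyphenyl]-5-[5,7-bis(benzyloxy)-3-iodo-4-oxo-4H-chromen-2-yl]-2,3-dihydro-1-benzofuran-3-yl]methyl acetate | COc1cc([C@@H]2Oc3c(OCc4ccccc4)cc(-c4oc5cc(OCc6ccccc6)cc(OCc6ccccc6)c5c(=O)c4I)cc3[C@H]2COC(C)=O)ccc1OCc1ccccc1 | intermediate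
26 | 2-[(2R,3S)-7-(benzyloxy)-2-[4-(benzyloxy)-3-methoxyphenyl]-3-(hydroxymethyl)-2,3-dihydro-1-benzofuran-5-yl]-5,7-bis(benzyloxy)-3-hydroxy-4H-chromen-4-one | COc1cc([C@@H]2Oc3c(OCc4ccccc4)cc(-c4oc5cc(OCc6ccccc6)cc(OCc6ccccc6)c5c(=O)c4O)cc3[C@H]2CO)ccc1OCc1ccccc1 | intermediate
27 | 2,3-dehydrosilychristin, 2-[(2R,3S)-7-hydroxy-2-(4-hydroxy-3-methoxyphenyl)-3-(hydroxymethyl)-2,3-dihydro-1-benzofuran-5-yl]-3,5,7-trihydroxy-4H-chromen-4-one | COc1cc([C@@H]2Oc3c(O)cc(-c4oc5cc(O)cc(O)c5c(=O)c4O)cc3[C@H]2CO)ccc1O | target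

**Step count**

Total: 21 steps. Longest linear sequence: 16 steps (1, 2, 5–14, 18–21) from 2,3-dihydroxybenzaldehyde.

**Steps most likely to fail, with fallbacks**

Step 19 (key step). The risk is loss of chemoselectivity: ICl may iodinate the dialkoxy arene rings (guaiacyl ring, C6/C8 of ring A once formed) in competition with the alkyne, or some 5-exo closure may occur. The fallback closes ring C without halogen and brings in the C3 oxygen by oxidation. It sets out from 23: BCl3 (1.1 equiv, CH2Cl2, −78 °C) removes one ortho benzyl group through the ketone chelate to give 1-[2,4-bis(benzyloxy)-6-hydroxyphenyl]-3-[(2R,3S)-3-(acetoxymethyl)-7-(benzyloxy)-2-[4-(benzyloxy)-3-methoxyphenyl]-2,3-dihydro-1-benzofuran-5-yl]prop-2-yn-1-one F1. DMAP in DMF at rt then effects the 6-endo oxa-Michael closure to [(2R,3S)-7-(benzyloxy)-2-[4-(benzyloxy)-3-methoxyphenyl]-5-[5,7-bis(benzyloxy)-4-oxo-4H-chromen-2-yl]-2,3-dihydro-1-benzofuran-3-yl]methyl acetate F2. Dimethyldioxirane (acetone/CH2Cl2, 0 °C), followed by catalytic p-TsOH to open the 2,3-epoxide, gives [(2R,3S)-7-(benzyloxy)-2-[4-(benzyloxy)-3-methoxyphenyl]-5-[5,7-bis(benzyloxy)-3-hydroxy-4-oxo-4H-chromen-2-yl]-2,3-dihydro-1-benzofuran-3-yl]methyl acetate F3. K2CO3 in MeOH removes the acetate, and the route is rejoined at 26.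

Step 20. The risk is hydroxide addition at C2 of the 3-iodochromone with opening or contraction of the pyranone ring, or simple loss of iodine, before copper-mediated C–O bond formation. The fallback replaces C–O coupling by C–B formation and oxidation. It sets out from 25: Miyaura borylation (PdCl2(dppf), bis(pinacolato)diboron, KOAc, dioxane, 80 °C) gives [(2R,3S)-7-(benzyloxy)-2-[4-(benzyloxy)-3-methoxyphenyl]-5-[5,7-bis(benzyloxy)-4-oxo-3-(4,4,5,5-tetramethyl-1,3,2-dioxaborolan-2-yl)-4H-chromen-2-yl]-2,3-dihydro-1-benzofuran-3-yl]methyl acetate F4. Aqueous NaOH/H2O2 in THF at 0 °C oxidises the C–B bond and saponifies the acetate, and the route is rejoined at 26.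

Step 10. The risk is insufficient enantiotopic discrimination (and cis/trans control) by the catalyst, because the reacting benzyloxy group is flanked by two ortho substituents and is twisted out of the arene plane. The fallback upgrades the material by classical resolution. It sets out from 13: NaOH in MeOH/H2O/THF at 50 °C epimerises and saponifies to (2R,3R)-7-(benzyloxy)-2-[4-(benzyloxy)-3-methoxyphenyl]-5-bromo-2,3-dihydro-1-benzofuran-3-carboxylic acid F5. This is crystallised to diastereomeric purity as its 1-phenylethylammonium salt F6 (with one enantiomer of the amine, whichever gives the less soluble salt of the wanted acid). After release of the acid with cold dilute citric acid, MeI/K2CO3 in DMF gives methyl (2R,3R)-7-(benzyloxy)-2-[4-(benzyloxy)-3-methoxyphenyl]-5-bromo-2,3-dihydro-1-benzofuran-3-carboxylate F7. Sonogashira coupling with 14 under the conditions of step 11 gives methyl (2R,3R)-7-(benzyloxy)-2-[4-(benzyloxy)-3-methoxyphenyl]-5-[(trimethylsilyl)ethynyl]-2,3-dihydro-1-benzofuran-3-carboxylate F8. NaOMe in MeOH removes the silyl group, and the route is rejoined at 16.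

**Further compounds**

F1 | step 19 | 1-[2,4-bis(benzyloxy)-6-hydroxyphenyl]-3-[(2R,3S)-3-(acetoxymethyl)-7-(benzyloxy)-2-[4-(benzyloxy)-3-methoxyphenyl]-2,3-dihydro-1-benzofuran-5-yl]prop-2-yn-1-one | COc1cc([C@@H]2Oc3c(OCc4ccccc4)cc(C#CC(=O)c4c(O)cc(OCc5ccccc5)cc4OCc4ccccc4)cc3[C@H]2COC(C)=O)ccc1OCc1ccccc1
F2 | step 19 | [(2R,3S)-7-(benzyloxy)-2-[4-(benzyloxy)-3-methoxyphenyl]-5-[5,7-bis(benzyloxy)-4-oxo-4H-chromen-2-yl]-2,3-dihydro-1-benzofuran-3-yl]methyl acetate | COc1cc([C@@H]2Oc3c(OCc4ccccc4)cc(-c4cc(=O)c5c(OCc6ccccc6)cc(OCc6ccccc6)cc5o4)cc3[C@H]2COC(C)=O)ccc1OCc1ccccc1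
F3 | step 19 | [(2R,3S)-7-(benzyloxy)-2-[4-(benzyloxy)-3-methoxyphenyl]-5-[5,7-bis(benzyloxy)-3-hydroxy-4-oxo-4H-chromen-2-yl]-2,3-dihydro-1-benzofuran-3-yl]methyl acetate | COc1cc([C@@H]2Oc3c(OCc4ccccc4)cc(-c4oc5cc(OCc6ccccc6)cc(OCc6ccccc6)c5c(=O)c4O)cc3[C@H]2COC(C)=O)ccc1OCc1ccccc1
F4 | step 20 | [(2R,3S)-7-(benzyloxy)-2-[4-(benzyloxy)-3-methoxyphenyl]-5-[5,7-bis(benzyloxy)-4-oxo-3-(4,4,5,5-tetramethyl-1,3,2-dioxaborolan-2-yl)-4H-chromen-2-yl]-2,3-dihydro-1-benzofuran-3-yl]methyl acetate | COc1cc([C@@H]2Oc3c(OCc4ccccc4)cc(-c4oc5cc(OCc6ccccc6)cc(OCc6ccccc6)c5c(=O)c4B4OC(C)(C)C(C)(C)O4)cc3[C@H]2COC(C)=O)ccc1OCc1ccccc1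
F5 | step 10 | (2R,3R)-7-(benzyloxy)-2-[4-(benzyloxy)-3-methoxyphenyl]-5-bromo-2,3-dihydro-1-benzofuran-3-carboxylic acid | COc1cc([C@@H]2Oc3c(OCc4ccccc4)cc(Br)cc3[C@H]2C(=O)O)ccc1OCc1ccccc1
F6 | step 10 | 1-phenylethylammonium (2R,3R)-7-(benzyloxy)-2-[4-(benzyloxy)-3-methoxyphenyl]-5-bromo-2,3-dihydro-1-benzofuran-3-carboxylate (amine drawn without its configuration) | COc1cc([C@@H]2Oc3c(OCc4ccccc4)cc(Br)cc3[C@H]2C(=O)[O-])ccc1OCc1ccccc1.CC([NH3+])c1ccccc1
F7 | step 10 | methyl (2R,3R)-7-(benzyloxy)-2-[4-(benzyloxy)-3-methoxyphenyl]-5-bromo-2,3-dihydro-1-benzofuran-3-carboxylate | COc1cc([C@@H]2Oc3c(OCc4ccccc4)cc(Br)cc3[C@H]2C(=O)OC)ccc1OCc1ccccc1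
F8 | step 10 | methyl (2R,3R)-7-(benzyloxy)-2-[4-(benzyloxy)-3-methoxyphenyl]-5-[(trimethylsilyl)ethynyl]-2,3-dihydro-1-benzofuran-3-carboxylate | COc1cc([C@@H]2Oc3c(OCc4ccccc4)cc(C#C[Si](C)(C)C)cc3[C@H]2C(=O)OC)ccc1OCc1ccccc1
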